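**Plan**

- Retrosynthetic cuts: the anisoyl C–O ester bond; the C6–O and C7–O bonds back to a C6=C7 ring alkene (with redox inversion at C7); the cyclopentane bond C3–C3a as a carbonyl-ene disconnection to a monocyclic cycloheptenone; the side-chain C=C (Wittig) and the C8a–allyl bond (Pd allylation); the ring C=C (metathesis) and an acetoacetate γ-C–C bond.
- Enabling feature: in the cyclopentane (C1–C2–C3–C3a–C8a) the tertiary carbinol C3a lies between the quaternary C8a and the isopropyl-bearing C3. This 2-isopropylcyclopentanol is what a C3a ketone gives in an ene reaction with a Me2C=CH terminus tethered at C8a. The bond formed is the one the isopropylidene terminus makes to the ring-fusion carbon in the presumed daucane biogenesis.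
- Forward order: seven-membered ring first (dianion alkylation, ring-closing metathesis), then quaternary C8a, then chain extension, then the cyclopentane last (step 9), then saturation, diol and ester. No protecting groups are used.
- Stereochemistry: C8a from the chiral Pd catalyst; C3a and C3 from the ene transition state under control of C8a; C6 and C7 from reagent approach anti to the angular methyl and hydroxyl (osmylation, then oxidation and hydride return at C7).

Key step: step 9

Remark: ring positions in 14–20 are cited with the azulene locants of 15 (C3 = CH–iPr, C3a = C–OH, C6 = C–Me, C7, C8a = C–Me). The facial sense of the Pd/(S)-t-BuPHOX alkylation is assumed by analogy with simple 2-methylcycloalkanone enolates.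

**Route**

Step 1
Reactants: 1 (ethyl 2-acetylpent-4-enoate), 2 (3-chloro-2-methylprop-1-ene)
Product: 4 ethyl 6-methyl-3-oxo-2-(prop-2-en-1-yl)hept-6-enoate, via sodium lithium dienolate 3 (not isolated)
Conditions: NaH, THF, 0 °C; n-BuLi, 0 °C; then 2, 0 °C → rt; 1 M HCl
Reagents that add atoms: none
Why: Acetoacetate dianion alkylation, in which the second deprotonation occurs at the terminal methyl and the more reactive γ-carbanion is alkylated by the allylic chloride; C2 stays epimerisable and is set later.

Step 2
Reactants: 4
Product: 5 ethyl 4-methyl-7-oxocyclohept-3-ene-1-carboxylate (racemic)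
Conditions: Grubbs second-generation catalyst (5 mol %), CH2Cl2 (5 mM), 40 °C
Reagents that add atoms: none
Why: Ring-closing olefin metathesis between the allyl alkene and the 1,1-disubstituted alkene should close the seven-membered ring as its trisubstituted alkene, with the methyl group fixed on the carbon remote from the ester-bearing centre.

Step 3
Reactants: 5, 6 (prop-2-en-1-ol)
Product: 7 prop-2-en-1-yl 4-methyl-7-oxocyclohept-3-ene-1-carboxylate (racemic)
Conditions: 6 (10 equiv), DMAP (0.3 equiv), toluene, 4 Å MS, reflux
Reagents that add atoms: none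
Why: DMAP-assisted transesterification of an enolisable β-keto ester; the allyl ester is introduced only after metathesis so that it cannot take part in ring closure.

Step 4
Reactants: 7
Product: 8 prop-2-en-1-yl 1,4-dimethyl-7-oxocyclohept-3-ene-1-carboxylate (racemic)
Conditions: K2CO3, MeI, acetone, 50 °C
Reagents that add atoms: iodomethane (CI)
Why: C-Alkylation of the stabilised β-keto ester enolate gives the racemic quaternary ester, whose configuration is irrelevant because the next step is stereoablative.

Step 5
Reactants: 8
Product: 9 (2R)-2,5-dimethyl-2-(prop-2-en-1-yl)cyclohept-4-en-1-one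
Conditions: Pd2(dba)3 (2.5 mol %), (S)-t-BuPHOX (6.25 mol %), toluene, 30 °C
Reagents that add atoms: none
Why: Pd-catalysed decarboxylative asymmetric allylic alkylation (Tsuji type), in which both enantiomers of 8 give the same Pd enolate/π-allyl pair and the (S)-PHOX ligand controls the face of C–C bond formation, which should set C2 as R (the spatial sense of (S)-2-allyl-2-methylcyclohexanone).

Step 6
Reactants: 9
Product: 11 (2R)-2-(3-hydroxypropyl)-2,5-dimethylcyclohept-4-en-1-one, via B-alkyl-9-BBN adduct 10 (not isolated)
Conditions: 9-BBN (1.3 equiv), THF, 0 °C → rt; then NaOH, H2O2, 0 °C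
Reagents that add atoms: 9-borabicyclo[3.3.1]nonane (B1C2CCCC1CCC2, boron kept only in 10), hydrogen peroxide (OO)
Why: Anti-Markovnikov hydroboration–oxidation, in which 9-BBN should add only to the monosubstituted alkene because the trisubstituted ring alkene and the hindered α-quaternary ketone react far more slowly.

Step 7
Reactants: 11
Product: 12 3-[(1R)-1,4-dimethyl-7-oxocyclohept-3-en-1-yl]propanal
Conditions: Dess–Martin periodinane (1.2 equiv), CH2Cl2, 0 °C → rt
Reagents that add atoms: none
Why: Dess–Martin oxidation of the primary alcohol under non-basic conditions, which avoids aldol reaction of the keto aldehyde.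

Step 8
Reactants: 12
Product: 13 (2R)-2,5-dimethyl-2-(4-methylpent-3-en-1-yl)cyclohept-4-en-1-one
Conditions: i-PrPPh3I, n-BuLi, THF, 0 °C; then 12, −78 → 0 °C
Reagents that add atoms: isopropyltriphenylphosphonium iodide (CC(C)[P+](c1ccccc1)(c1ccccc1)c1ccccc1.[I-])
Why: Wittig olefination, in which the non-stabilised isopropylidene ylide should react with the aldehyde far faster than with the neopentyl-type ketone and installs the Me2C=CH terminus that serves as ene donor.

Step 9
Reactants: 13
Product: 14 (3R,3aS,8aR)-6,8a-dimethyl-3-(prop-1-en-2-yl)-2,3,4,5,8,8a-hexahydroazulen-3a(1H)-ol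
Conditions: Me2AlCl (2.0 equiv), CH2Cl2, −78 → −20 °C; aq. Rochelle salt
Reagents that add atoms: none
Why: Me2AlCl activates the C1 ketone of 13, and the Me2C=CH terminus adds through its CH carbon to the carbonyl carbon while an allylic hydrogen of one terminal methyl passes to oxygen in a six-membered array; this closes the cyclopentane and forms the tertiary aluminium alkoxide and the isopropenyl group in one event, and the reagent removes the transferred proton as methane so that no free acid can start 1,2-shifts or dehydration. The closest known reaction type is the Lewis-acid-promoted type I intramolecular carbonyl-ene (Prins-type) cyclisation of δ,ε-unsaturated aldehydes and ketones to 2-isopropenylcycloalkanols, and the bond made is the one that the isopropylidene terminus makes to the ring-fusion carbon in the presumed daucane biogenesis. The ring closes in a 5-exo-trig mode with respect to the carbonyl group (the C=O bond is exocyclic to the new ring), and the attacking alkene also lies outside the ring. C3a is controlled by the three-carbon tether, which leaves the quaternary centre on one face of the seven-membered ring and can reach the adjacent carbonyl carbon only from that face, so the ring fusion is cis and the hydroxyl is cis to the angular methyl; C3 is controlled by the cyclic ene transition state, in which the carbonyl oxygen and the isopropylidene carbon must lie on the same side of the forming ring for hydrogen transfer, so the isopropenyl group ends cis to the hydroxyl and away from the ring methylene C4. The step needs chemoselectivity for the side-chain alkene over the ring alkene and for ene closure over methyl transfer from aluminium; the first is secured because attack of the ring alkene on the carbonyl would form a four-membered ring, the second by the low temperature and the intramolecular five-ring pathway.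

Step 10
Reactants: 14
Product: 15 (3R,3aS,8aR)-6,8a-dimethyl-3-(propan-2-yl)-2,3,4,5,8,8a-hexahydroazulen-3a(1H)-ol
Conditions: H2 (1 atm), RhCl(PPh3)3 (5 mol %), benzene/EtOH, rt
Reagents that add atoms: none
Why: Homogeneous hydrogenation with Wilkinson's catalyst should be selective for the 1,1-disubstituted isopropenyl alkene over the trisubstituted ring alkene, and no stereocentre is formed or touched.

Step 11
Reactants: 15
Product: 16 (3R,3aS,6R,7S,8aR)-6,8a-dimethyl-3-(propan-2-yl)decahydroazulene-3a,6,7-triol
Conditions: OsO4 (5 mol %), NMO (1.5 equiv), acetone/H2O, rt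
Reagents that add atoms: osmium tetroxide (O=[Os](=O)(=O)=O), 4-methylmorpholine N-oxide (C[N+]1([O-])CCOCC1), water (O)
Why: Upjohn dihydroxylation (concerted syn [3+2] addition of OsO4), in which osmium should add to C6=C7 from the face opposite the C8a methyl and C3a hydroxyl, setting C6 in its final configuration and C7 as the epimer to be inverted.

Step 12
Reactants: 16
Product: 17 (3R,3aS,6R,8aR)-3a,6-dihydroxy-6,8a-dimethyl-3-(propan-2-yl)octahydroazulen-7(1H)-one (locants as in 15)
Conditions: Dess–Martin periodinane (1.2 equiv), CH2Cl2, 0 °C → rt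
Reagents that add atoms: none
Why: Dess–Martin oxidation of the only secondary hydroxyl; the two tertiary hydroxyls cannot be oxidised and C6 is not enolisable, so its configuration is safe.

Step 13
Reactants: 17
Product: 18 (3R,3aS,6R,7R,8aR)-6,8a-dimethyl-3-(propan-2-yl)decahydroazulene-3a,6,7-triol
Conditions: NaBH4, MeOH, −40 → 0 °C
Reagents that add atoms: none
Why: Borohydride reduction of the α-hydroxy ketone, in which hydride should attack C7 from the face of the C6 hydroxyl and anti to the C6 and C8a methyl groups, placing the new hydroxyl trans to the C6 hydroxyl (7R).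

Step 14
Reactants: 18, 19 (4-methoxybenzoyl chloride)
Product: 20 (3R,3aS,6R,7R,8aR)-3a,6-dihydroxy-6,8a-dimethyl-3-(propan-2-yl)decahydroazulen-7-yl 4-methoxybenzoate (locants as in 15; the target)
Conditions: 19 (1.3 equiv), pyridine, DMAP (cat.), CH2Cl2, 0 °C → rt
Reagents that add atoms: none
Why: DMAP-catalysed acylation (nucleophilic catalysis) should occur only at the secondary C7 hydroxyl because the C3a and C6 hydroxyls are tertiary.

**Compound list**

1 | ethyl 2-acetylpent-4-enoate | CCOC(=O)C(CC=C)C(C)=O | starting material
2 | 3-chloro-2-methylprop-1-ene | CC(=C)CCl | starting material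
3 | sodium lithium dienolate of 1 | C=CCC(C(=C)[O-])=C([O-])OCC.[Li+].[Na+] | intermediate
4 | ethyl 6-methyl-3-oxo-2-(prop-2-en-1-yl)hept-6-enoate | CCOC(=O)C(CC=C)C(=O)CCC(C)=C | intermediate
5 | ethyl 4-methyl-7-oxocyclohept-3-ene-1-carboxylate (racemic) | CCOC(=O)C1CC=C(C)CCC1=O | intermediate
6 | prop-2-en-1-ol | C=CCO | starting material
7 | prop-2-en-1-yl 4-methyl-7-oxocyclohept-3-ene-1-carboxylate (racemic) | C=CCOC(=O)C1CC=C(C)CCC1=O | intermediate
8 | prop-2-en-1-yl 1,4-dimethyl-7-oxocyclohept-3-ene-1-carboxylate (racemic) | C=CCOC(=O)C1(C)CC=C(C)CCC1=O | intermediate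
9 | (2R)-2,5-dimethyl-2-(prop-2-en-1-yl)cyclohept-4-en-1-one | CC1=CC[C@@](C)(CC=C)C(=O)CC1 | intermediate
10 | B-alkyl-9-BBN adduct of 9 | CC1=CC[C@@](C)(CCCB2C3CCCC2CCC3)C(=O)CC1 | intermediate
11 | (2R)-2-(3-hydroxypropyl)-2,5-dimethylcyclohept-4-en-1-one | CC1=CC[C@@](C)(CCCO)C(=O)CC1 | intermediate
12 | 3-[(1R)-1,4-dimethyl-7-oxocyclohept-3-en-1-yl]propanal | CC1=CC[C@@](C)(CCC=O)C(=O)CC1 | intermediate
13 | (2R)-2,5-dimethyl-2-(4-methylpent-3-en-1-yl)cyclohept-4-en-1-one | CC1=CC[C@@](C)(CCC=C(C)C)C(=O)CC1 | intermediate
14 | (3R,3aS,8aR)-6,8a-dimethyl-3-(prop-1-en-2-yl)-2,3,4,5,8,8a-hexahydroazulen-3a(1H)-ol | CC1=CC[C@@]2(C)CC[C@H](C(C)=C)[C@@]2(O)CC1 | intermediate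
15 | (3R,3aS,8aR)-6,8a-dimethyl-3-(propan-2-yl)-2,3,4,5,8,8a-hexahydroazulen-3a(1H)-ol | CC1=CC[C@@]2(C)CC[C@H](C(C)C)[C@@]2(O)CC1 | intermediate
16 | (3R,3aS,6R,7S,8aR)-6,8a-dimethyl-3-(propan-2-yl)decahydroazulene-3a,6,7-triol | O[C@H]1C[C@@]2(C)CC[C@H](C(C)C)[C@@]2(O)CC[C@@]1(C)O | intermediate
17 | (3R,3aS,6R,8aR)-3a,6-dihydroxy-6,8a-dimethyl-3-(propan-2-yl)octahydroazulen-7(1H)-one | O=C1C[C@@]2(C)CC[C@H](C(C)C)[C@@]2(O)CC[C@@]1(C)O | intermediate
18 | (3R,3aS,6R,7R,8aR)-6,8a-dimethyl-3-(propan-2-yl)decahydroazulene-3a,6,7-triol | O[C@@H]1C[C@@]2(C)CC[C@H](C(C)C)[C@@]2(O)CC[C@@]1(C)O | intermediate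
19 | 4-methoxybenzoyl chloride | COc1ccc(cc1)C(Cl)=O | starting material
20 | (3R,3aS,6R,7R,8aR)-3a,6-dihydroxy-6,8a-dimethyl-3-(propan-2-yl)decahydroazulen-7-yl 4-methoxybenzoate | COc1ccc(C(=O)O[C@@H]2C[C@@]3(C)CC[C@H](C(C)C)[C@@]3(O)CC[C@@]2(C)O)cc1 | target

**Totals and risks**

Total step count: 14. Longest linear sequence: 14 steps (from 1).

Steps most likely to fail:

1. Step 9. The ene closure may turn stepwise: an open zwitterion could undergo 1,2-hydride or alkyl shift or chloride capture, or the cis selectivity at C3 could be lost. Fallback (from 12, back at 14): the aldehyde 12 is treated with the ylide of [1-(trimethylsilyl)propan-2-yl]triphenylphosphonium iodide (made from ethylidenetriphenylphosphorane and (iodomethyl)trimethylsilane, then n-BuLi) to give the allylsilane (2R)-2,5-dimethyl-2-[4-methyl-5-(trimethylsilyl)pent-3-en-1-yl]cyclohept-4-en-1-one F1. An intramolecular Hosomi–Sakurai reaction (TiCl4, CH2Cl2, −78 °C) should then close the ring by γ-attack on the ketone; the β-silyl cation should collapse by desilylation before any shift, and the route is rejoined at 14.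

2. Step 11. Osmylation may show poor facial selectivity (attack from the face of the angular substituents) or slow turnover on the hindered trisubstituted alkene. Fallback (from 15, back at 18, bypassing 16 and 17): hydroxyl-directed epoxidation of 15 (VO(acac)2, t-BuOOH, CH2Cl2) should give the epoxide syn to the C3a hydroxyl, (3R,3aS,6S,7R,8aR)-6,7-epoxy-6,8a-dimethyl-3-(propan-2-yl)decahydroazulen-3a-ol F7. Acid-catalysed hydrolysis (cat. HClO4, THF/H2O) should open it at the tertiary C6 with inversion, which gives the trans-diol 18; the C3a hydroxyl, being syn to the epoxide oxygen, cannot open it transannularly.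

3. Step 5. Enantioselectivity may erode in the alkylation of a seven-membered enolate. Fallback (from 8, back at 12): deallylative decarboxylation of 8 (Pd(OAc)2, PPh3, HCO2H, Et3N, THF) gives racemic 2,5-dimethylcyclohept-4-en-1-one F2. Condensation with (R)-1-phenylethylamine (cat. TsOH, toluene, Dean–Stark) gives the imine N-[(1R)-1-phenylethyl]-2,5-dimethylcyclohept-4-en-1-imine F3. Its more substituted secondary enamine tautomer should add to methyl acrylate on one face (auxiliary-controlled deracemising Michael addition) to give methyl 3-[(1R)-1,4-dimethyl-7-{[(1R)-1-phenylethyl]imino}cyclohept-3-en-1-yl]propanoate F4. Hydrolysis (aq. AcOH) gives the keto ester methyl 3-[(1R)-1,4-dimethyl-7-oxocyclohept-3-en-1-yl]propanoate F5. LiAlH4 reduction gives the diol (2R)-2-(3-hydroxypropyl)-2,5-dimethylcyclohept-4-en-1-ol F6 (carbinol epimers), and double Dess–Martin oxidation returns the route to 12.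

Further compounds
F1 | step 9 | (2R)-2,5-dimethyl-2-[4-methyl-5-(trimethylsilyl)pent-3-en-1-yl]cyclohept-4-en-1-one | CC1=CC[C@@](C)(CCC=C(C)C[Si](C)(C)C)C(=O)CC1
F2 | step 5 | 2,5-dimethylcyclohept-4-en-1-one (racemic) | CC1=CCC(C)C(=O)CC1
F3 | step 5 | N-[(1R)-1-phenylethyl]-2,5-dimethylcyclohept-4-en-1-imine | CC1=CCC(C)C(=N[C@H](C)c2ccccc2)CC1
F4 | step 5 | methyl 3-[(1R)-1,4-dimethyl-7-{[(1R)-1-phenylethyl]imino}cyclohept-3-en-1-yl]propanoate | CC1=CC[C@@](C)(CCC(=O)OC)C(=N[C@H](C)c2ccccc2)CC1
F5 | step 5 | methyl 3-[(1R)-1,4-dimethyl-7-oxocyclohept-3-en-1-yl]propanoate | CC1=CC[C@@](C)(CCC(=O)OC)C(=O)CC1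
F6 | step 5 | (2R)-2-(3-hydroxypropyl)-2,5-dimethylcyclohept-4-en-1-ol | CC1=CC[C@@](C)(CCCO)C(O)CC1
F7 | step 11 | (3R,3aS,6S,7R,8aR)-6,7-epoxy-6,8a-dimethyl-3-(propan-2-yl)decahydroazulen-3a-ol | O1[C@@H]2C[C@@]3(C)CC[C@H](C(C)C)[C@@]3(O)CC[C@]12C
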